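**Retrosynthetic overview**
1. Target 8 is a (3S,5S) 1,3-anti diol with O3 acetylated and O5 free. The enabling feature is that O5 and the benzylic carbon C1 are 1,5-related across C2–C3–C4, so they can be tied into a temporary tetrahydropyran (ring atoms O5, C1, C2, C3, C4, C5) whose C1–O bond is benzylic to the electron-rich 3,4-dimethoxyphenyl ring and therefore cleavable again.
2. Last disconnection (ring opened): C1–O hydrogenolysis of the all-cis 2-aryl-4-acetoxy-6-pentyltetrahydropyran 7, which already carries the acetate on O3 and holds O5 as the ring oxygen; all-cis 7 maps onto the anti open chain.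
3. Key disconnection (ring formed): three-component acetoxy-Prins cyclisation of (S)-non-1-en-4-ol 3, 3,4-dimethoxybenzaldehyde 4 and acetic acid, which makes the C1–C2 bond, the O3 acetate and the C3 stereocentre and differentiates the two oxygens in one operation.
4. Alcohol 3 comes from hexanal 1 by asymmetric allylboration, which sets C5.
5. Ring order: only one ring, the tetrahydropyran, formed in step 2 and opened in step 3.

Key step: step 2

Remark: locants C1–C10, O3 and O5 refer to the decane chain of the target counted from the benzylic carbon; in the tetrahydropyran, chain C1, C3 and C5 are ring C2, C4 and C6.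

Step 1
Reactants: 1 hexanal
Product: 3 (S)-non-1-en-4-ol, via borinate ester 2 (not isolated)
Conditions: lIpc2B(allyl) (from (−)-α-pinene, salt-free pentane solution), Et2O, −78 °C; then NaOH, H2O2, 0 °C to rt
Reagents that add atoms: B-allyldiisopinocampheylborane derived from (−)-α-pinene, C=CCB([C@H]1C[C@H]2C[C@@H]([C@@H]1C)C2(C)C)[C@H]1C[C@H]2C[C@@H]([C@@H]1C)C2(C)C
Why: Brown asymmetric allylboration, in which the allyl group is transferred through a closed chair Zimmerman–Traxler transition state and the isopinocampheyl groups from (−)-α-pinene should direct it to the Re face of hexanal, setting the (S)-carbinol centre (chain C5) before alkaline peroxide cleaves borinate 2.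

Step 2
Reactants: 3 (S)-non-1-en-4-ol; 4 3,4-dimethoxybenzaldehyde
Product: 7 (2S,4R,6S)-2-(3,4-dimethoxyphenyl)-6-pentyltetrahydro-2H-pyran-4-yl acetate (all-cis), via oxocarbenium ion 5 (not isolated), via tetrahydropyranyl cation 6 (not isolated)
Conditions: BF3·OEt2, AcOH, TMSOAc, cyclohexane/CH2Cl2, 0 °C to rt; NaHCO3 quench
Reagents that add atoms: acetic acid, CC(=O)O (trimethylsilyl acetate, CC(=O)O[Si](C)(C)C, present as water and fluoride scavenger, can deliver the same acetate)
Why: Condensation of the hydroxyl of 3 with aldehyde 4 should give the aryl-conjugated (E)-oxocarbenium ion 5, whose terminal alkene carbon attacks the benzylic oxocarbenium carbon through a chair transition state (6-endo-trig Prins cyclisation, the only ring closed), forming the C1–C2 bond and the secondary cation 6, which acetate captures. The closest known reaction type is the three-component acetoxy-Prins cyclisation of homoallylic alcohols with aldehydes, aromatic ones included, under BF3·OEt2/AcOH/TMSOAc. The existing C6 stereocentre (pentyl equatorial in the chair) controls both new centres: the (E)-ion places the aryl group equatorial at C2, and equatorial attack of acetate on the hyperconjugatively delocalised chair cation 6 places the acetate at C4 cis to the pentyl group, which is the 1,3-anti relationship of the open chain. The step needs 4,6-cis selectivity and retention of the carbinol configuration. The first is secured by the chair cation with two equatorial substituents; the second by the aliphatic carbinol carbon, which cannot ionise, and by ion 5 being the favoured partner of the 2-oxonia-Cope equilibrium, both partners cyclising through chair transition states to the same tetrahydropyran. The C2 centre is temporary, so its configuration is not critical.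

Step 3
Reactants: 7 (2S,4R,6S)-2-(3,4-dimethoxyphenyl)-6-pentyltetrahydro-2H-pyran-4-yl acetate
Product: 8 (3S,5S)-1-(3,4-dimethoxyphenyl)-5-hydroxydecan-3-yl acetate
Conditions: H2 (1–3 bar), Pd(OH)2/C, EtOAc, rt
Reagents that add atoms: none
Why: Heterogeneous hydrogenolysis of the cyclic benzylic C–O bond (the reaction type of O-benzyl ether hydrogenolysis) should open the ring at C1–O to the benzylic methylene and the free C5 hydroxyl without touching the C3 and C5 stereocentres, the aliphatic acetate or the aryl methyl ethers, and the neutral medium should keep 1,3-acetyl migration slow.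

**Compound list**
1 | hexanal | CCCCCC=O | starting material
2 | (S)-non-1-en-4-yl diisopinocampheylborinate (Ipc groups from (−)-α-pinene) | CCCCC[C@@H](CC=C)OB([C@H]1C[C@H]2C[C@@H]([C@@H]1C)C2(C)C)[C@H]1C[C@H]2C[C@@H]([C@@H]1C)C2(C)C | intermediate
3 | (S)-non-1-en-4-ol | CCCCC[C@H](O)CC=C | intermediate
4 | 3,4-dimethoxybenzaldehyde | COc1ccc(C=O)cc1OC | starting material
5 | (E)-(3,4-dimethoxybenzylidene)[(S)-non-1-en-4-yl]oxonium ion | CCCCC[C@@H](CC=C)/[O+]=C/c1ccc(OC)c(OC)c1 | intermediate
6 | 2,6-cis-2-(3,4-dimethoxyphenyl)-6-pentyltetrahydropyran-4-yl cation (chair, both substituents equatorial) | CCCCC[C@H]1C[CH+]C[C@@H](c2ccc(OC)c(OC)c2)O1 | intermediate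
7 | (2S,4R,6S)-2-(3,4-dimethoxyphenyl)-6-pentyltetrahydro-2H-pyran-4-yl acetate | CCCCC[C@H]1C[C@@H](OC(C)=O)C[C@@H](c2ccc(OC)c(OC)c2)O1 | intermediate
8 | (3S,5S)-1-(3,4-dimethoxyphenyl)-5-hydroxydecan-3-yl acetate | CCCCC[C@H](O)C[C@H](CCc1ccc(OC)c(OC)c1)OC(C)=O | target

Total step count: 3
Longest linear sequence: 3

**Steps most likely to fail**

Step 2. The stabilised ion 5 cyclises slowly, so reversible 2-oxonia-Cope rearrangement followed by hydrolysis may exchange the side chains (symmetrical 2,6-dipentyl and 2,6-diaryl tetrahydropyrans). Ionisation of the electron-rich benzylic C–O bond of the rearranged ion may also erode enantiomeric purity, and capture of cation 6 by fluoride instead of acetate is a further leak. The fallback generates the oxocarbenium ion under anhydrous conditions with neither free aldehyde nor free alcohol present. It sets out from 3, which is acylated with 3,4-dimethoxybenzoyl chloride (Et3N, DMAP, CH2Cl2) to (S)-non-1-en-4-yl 3,4-dimethoxybenzoate F1. Reduction with DIBAL-H at −78 °C and trapping of the aluminium hemiacetal in the same flask with Ac2O, pyridine and DMAP should give the α-acetoxy ether (3,4-dimethoxyphenyl)[(S)-non-1-en-4-yloxy]methyl acetate F2 as a mixture of epimers at the acetal carbon, which does not matter. Ionisation of F2 with BF3·OEt2/AcOH in hexanes at 0 °C should pass through 5 and 6 and return to the route at 7.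

Step 3. Cleavage of the benzylic C–O bond on the catalyst surface may be slow, and forcing it with acid would open the way to 1,3-acetyl migration from O3 to the newly freed O5. The fallback replaces surface hydrogenolysis by ionic hydrogenation. It sets out from 7, which is treated with Et3SiH and BF3·OEt2 in CH2Cl2 at −40 to 0 °C. Coordination of the ring oxygen and heterolysis should give the 3,4-dimethoxybenzyl-type cation, which takes hydride from the silane. Short contact time at low temperature limits participation of the acetate carbonyl, and aqueous work-up frees the C5 hydroxyl, returning to the route at 8 with no new isolated compound.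

Step 1. Facial selectivity of allyl transfer to an unbranched aldehyde may be incomplete, and separation from isopinocampheol may be tedious; 3 of lower enantiomeric purity would carry through to the target. The fallback takes the stereocentre from a kinetic resolution instead. It sets out from 1, which is methylenated under Corey–Chaykovsky conditions (trimethylsulfonium iodide, NaH, DMSO/THF) to racemic 2-pentyloxirane F3. Hydrolytic kinetic resolution with (S,S)-(salen)Co(III)OAc and 0.55 equiv of water should leave (S)-2-pentyloxirane F4. Opening at the terminal carbon with vinylmagnesium bromide and catalytic CuI in THF at −30 °C keeps the configuration and returns to the route at 3.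

**Further compounds**
F1 | step 2 | (S)-non-1-en-4-yl 3,4-dimethoxybenzoate | CCCCC[C@@H](CC=C)OC(=O)c1ccc(OC)c(OC)c1
F2 | step 2 | (3,4-dimethoxyphenyl)[(S)-non-1-en-4-yloxy]methyl acetate (epimers at the acetal carbon) | CCCCC[C@@H](CC=C)OC(OC(C)=O)c1ccc(OC)c(OC)c1
F0 | step 3 | none | none
F3 | step 1 | racemic 2-pentyloxirane | CCCCCC1CO1
F4 | step 1 | (S)-2-pentyloxirane | CCCCC[C@H]1CO1
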